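(Readings and results are simulated on assumed constants; the scatter is artificial.)

We have to choose between two loadings, and the choice rests on which of them leaves the right-handed substrate in the higher excess after the stated time.

| setting | south | beta | delta |
|---|---|---|---|
| left-handed substrate | 0.034 M | 0.050 M | 0.050 M |
| right-handed substrate | 0.034 M | 0.050 M | 0.050 M |
| gas | 3.6 mM (held) | 3.6 mM (held) | 3.6 mM (held) |
| precatalyst | 18 mol% | 18 mol% | 25 mol% |
| remark | run made earlier |  |  |
| time |  | 40 h | 40 h |

south run (percent of the left-handed substrate and right-handed substrate together charged)

| time / h | right-handed substrate / % | left-handed substrate / % |
|---|---|---|
| 1.00 | 50.1 | 48.1 |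
| 3.00 | 49.2 | 44.7 |
| 5.00 | 45.8 | 38.9 |
| 8.00 | 43.3 | 34.9 |

(readings scatter by 1 percentage point)

- catalyst is single-handed; left-handed substrate and right-handed substrate are mirror images of each other, charged as a racemate, each of them at the stated concentration
- at the start none of partner is dissolved
- what was read earlier has a scatter of 1 percentage point, one standard deviation
- steps thought possible: partner + catalyst + left-handed substrate -> catalyst + left-handed product; partner + catalyst + right-handed substrate -> catalyst + right-handed product; partner + precatalyst -> catalyst + spent reagent; gas <-> partner
- an excess is the difference of the two amounts in percent of their sum
- an excess is below zero if the other one leads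
- no earlier run changes the charge of precatalyst; that part of a forecast is a guess

1. which of the two ends with the higher excess of right-handed substrate over left-handed substrate among what is left of the two ("neither" if they lie within 2 percentage points) (beta / delta / neither)
2. excess of right-handed substrate over left-handed substrate among what is left of the two at the end, beta
3. excess of right-handed substrate over left-handed substrate among what is left of the two at the end, delta

Both colleagues agree on where each flask is heading: with partner held up by the gas, both substrates are on their way to product, so the excess is a question of how far the flask has got and of one ratio. Take the logarithm of the fraction left of the left-handed substrate and divide it by the same logarithm for the right-handed substrate. This ratio is the selectivity factor, and south at 8.00 h reads 2.50, while its 5.00 h reading gives 2.86. Both steps take the same partner and the same catalyst, so these cancel in the ratio, and I carry the later reading forward.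

The first colleague says speed follows the amount of catalyst. South's logarithm for the left-handed substrate falls by 0.0495 h⁻¹ between its 3.00 h and 8.00 h readings. Beta holds 1.47 times south's catalyst and delta 2.04 times, if the precatalyst converts entirely. Scaling the fall and applying the selectivity factor, I get 70.3 % for beta and 83.7 % for delta. The loading step is a guess, since south never varied it.

The second colleague says the flask consumes partner as fast as gas dissolves, so equal gas means equal loss per hour. South's loss, carried over to the larger charge, takes 85.4 % of either flask, which gives equal excesses and the answer neither. I commit to the first view.

The forecast says delta, at 72 % for beta and 83 % for delta, and remarks “South cannot distinguish these cases, so I shade both down.”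

The flask gives delta, with 77.9 % in beta and 88.9 % in delta, a gap of 11 percentage points. Partner does stand lower in the earlier hours, which is as far as the flask goes towards the gas view: delta read at 10.0 h holds partner at 72.3 % of saturation, against 96.2 % at 40.0 h.

    partner + catalyst + left-handed substrate → catalyst + left-handed product (k = 0.890 L² mol⁻² s⁻¹)
    partner + catalyst + right-handed substrate → catalyst + right-handed product (k = 0.339 L² mol⁻² s⁻¹)
    partner + precatalyst → catalyst + spent reagent (k = 0.114 L mol⁻¹ s⁻¹)
    gas ⇌ partner, rate k4*(csat - [partner]) (kL = 0.00109 s⁻¹)

Applied to the right-handed rests, the selectivity factor gives 4.04 % of the left-handed charge for beta, where 3.4 % stands, and 1.28 % for delta, where 1.0 % stands. In delta the left-handed substrate has a half-life of 6.7 h at 9.56 h and 5.0 h at 40.0 h, each short against the 40 h of the run. By then the left-handed step uses partner at 0.15 of the rate of the right-handed step.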